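**Analysis of the target**

The target 21 is a biflavone built from two 2-aryl-4H-chromen-4-one units joined by one C–C bond: C8 of ring A of a chrysoeriol unit (5,7,4'-trihydroxy-3'-methoxyflavone) is bonded to C3' of ring B of an apigenin unit (5,7,4'-trihydroxyflavone). It has no stereogenic centre; the only stereo element that could matter is the C8–C3' axis, flanked by C7–OH, the ring oxygen on C8a and C4'–OH. The molecule holds six phenols, two of them (C5–OH of each unit) chelated to the C4 carbonyls, and one aryl methyl ether that must stay while every other oxygen is set free. It also holds two γ-pyranones whose C2=C3–C4=O system is open to organolithium reagents, to hot hydroxide and, less readily, to hydrogenation. The synthesis is hard for three reasons: the two halves differ only by one methoxy group and so must be grown separately, the hindered biaryl bond must sit at C8 and not at C6, and the free polyphenol is poorly soluble, so deprotection has to come last. The strategy rests on ring A of the apigenin unit: C8a (bearing O1) and C4a (bearing C4) are neighbours on a benzene ring oxygenated at C5 and C7, so they are the two termini of a 3,5-dioxygenated benzyne. O1, C4 and the carbonyl oxygen on C4 are together one carboxyl group, and C3 and C2 are an alkyne on C1' of ring B, so an arylpropiolic acid and the aryne account for the whole apigenin pyranone and ring A.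

**Retrosynthetic reasoning**

21 to 20. The six O–H bonds are traced back to six benzyl ethers. Benzyl is chosen because the C3' methoxy group must survive; methyl ethers on the other oxygens could not be removed selectively beside it. The forward step is a neutral hydrogenolysis that leaves the methyl ether and both pyranones alone.

20 to 19. The O1–C2 bond of the apigenin pyranone is cut, which gives the isomeric ortho-hydroxyaryl ynone 19. Nothing is lost or gained in atoms. The forward step has to close the six-membered ring (6-endo) and not the five-membered one (5-exo).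

19 to 12 and 17. The bonds C4–C4a and O1–C8a of the apigenin unit are cut together. They run to adjacent carbons of one benzene ring and both partner atoms belong to the carboxyl group of 12, so the cut releases ring A as aryne 18, stored as silyl triflate 17. This is preferred to cutting the biaryl bond last, because ring A then arrives with its oxygen pattern already in place while the complete chrysoeriol unit and the hindered axis are only spectators. The forward reaction has to add the carboxylate across the unsymmetrical aryne in one orientation and then move the acyl group from oxygen to carbon instead of stopping at O-arylation.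

12 to 11 to 10. The carboxyl carbon is removed from the alkyne terminus of 12, which gives 11, and the terminal alkyne carbon is then removed, which gives aldehyde 10. An aldehyde is carried through the cross-coupling because a terminal alkyne or a free propiolic acid would interfere with the palladium catalyst. Both forward steps (one-carbon homologation, C–H carboxylation) work without organolithium reagents, which the pyranone would not tolerate.

10 to 6 and 9. The C8–C3' biaryl bond is cut, the only bond between the two halves. The halide is placed on the crowded, electron-rich C8 of the finished chrysoeriol unit 6 and boron on the simple one-ring piece 9, so that the sensitive boron partner is cheap and can be used in excess. The forward step is a palladium-catalysed coupling that has to form a biaryl with three ortho substituents.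

6 to 5 to 3 and 4, then 3 to 2 to 1. The chrysoeriol pyranone is opened at O1–C2 (oxidative cyclisation of chalcone 5) and at C2–C3 (aldol condensation of ketone 3 with aldehyde 4). The C–I bond is traced back to iodination of 2, where the one free phenol directs the halogen to its ortho position; 2 comes from 1 by selective benzylation. That phenol oxygen later becomes O1, so the iodine is fixed at C8 before the heterocycle exists and the C6/C8 question does not arise at the flavone stage.

9 to 8 to 7. The C–B bond comes from the C–Br bond of 8, and 8 from phenol 7 by benzylation.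

17 to 14 to 13. The ortho-silyl triflate 17 is traced to ortho-bromophenol 14 through silyl ether 15, bromine–lithium exchange with silyl migration from oxygen to carbon to give phenolate 16, and triflation of 16. The bromine of 14 comes from ortho-bromination of 13.

**Alternatives that were turned down**

Alternative 1: Ring A of the chrysoeriol unit is dismantled completely (C8–C8a, C6–C7 and C4a–C8a). Four carbons come from 3-ethoxycyclobut-2-en-1-one A1 and two from the triisopropylsiloxyalkyne A2, which already carries ring B of the apigenin unit with its formyl group masked as a dioxolane.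
- Forward key step: heating A1 with A2 would trigger a four-electron electrocyclic opening of A1, a [2+2] addition to the electron-rich triple bond of A2, a second four-electron opening and a six-electron closure. The product would be phenol A3, with C8a–OH free, the C7 oxygen silylated and the C5 oxygen ethylated.
- For: the hindered C8–C3' bond is never made by coupling, since it is the aryl–alkyne bond of A2 and the ring grows around it. The C6/C8 question is settled by construction and the three oxygens arrive differentiated. On the biaryl bond this route is stronger than the chosen one.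
- Against: A3 contains neither pyranone. C4a would have to be acylated next to the free hydroxyl while C6 is also free and activated. Both heterocycles would then be built one after the other. The C5 ethyl ether would have to be cleaved at the very end by a Lewis acid in the presence of the C3' methoxy group. Making A2 needs strongly basic organolithium chemistry of its own.
- Comparison: about five steps to A2 and about ten after A3, against fourteen steps in all for the chosen route with only two after the key step. The chosen strategy accepts one hindered coupling and offers in return a late, convergent key step on finished fragments and a single kind of protecting group.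

Alternative 2: The C3–C4 bond of the chrysoeriol pyranone is cut, with the 1,3-dicarbonyl masked as an isoxazole.
- Forward key step: the biaryl aldoxime A4, which carries the finished protected apigenin unit, would be oxidised in the flask by PhI(OAc)2 to nitrile oxide A5. A5 would add to the terminal alkyne 1-(benzyloxy)-4-ethynyl-2-methoxybenzene A6, carbon to the terminal alkyne carbon and oxygen to the internal one, to give the 3,5-diarylisoxazole A7.
- For: the cycloaddition is neutral, mild and regiodefined for a terminal alkyne, and A6 is a simple one-ring partner that can be used in excess. A5 has two ortho substituents and should dimerise slowly. The carbon skeleton of the pyranone is set without enolate chemistry. The route is as convergent as the chosen one.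
- Against: ring A of A4 is pentasubstituted, and its biaryl bond still has to be made by cross-coupling at a carbon lying between a benzyloxy group and a methoxymethyl-protected oxygen, which is no easier than in 10. Two kinds of phenol protection are needed. After A7 the N–O bond must be cleaved reductively without touching six benzyl ethers, the nitrogen hydrolysed off, the methoxymethyl group removed and the ring closed by dehydration before the final hydrogenolysis.
- Comparison: at least four operations follow the key step, against two in the chosen route. The chosen strategy makes the corresponding pyranone bonds of the other unit directly, with no masking group to install and remove.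

Alternative 3: Ring B of the apigenin unit is cut at C2'–C3' and C4'–C5'.
- Forward key step: methyl coumalate A8 and the 8-(triisopropylsiloxyethynyl)flavone A9 would combine in a [4+2] cycloaddition of inverse electron demand, the nucleophilic alkyne carbon on C8 of A9 bonding to C6 of the pyranone ring of A8. Loss of CO2 from the bridged adduct would aromatise it to the para-siloxybenzoate A10.
- For: ring B is grown on a linear alkyne, where the crowding at C8 costs little, so the biaryl bond again needs no coupling. The regiochemistry follows from the polarisation of both partners, A8 is an inexpensive diene, and its ester marks C1'. On the biaryl bond this route is stronger than the chosen one.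
- Against: A9 is an ynol silyl ether on a flavone. The usual entries to such ethers need strongly basic organolithium chemistry, which the pyranone would not survive, and the ether is sensitive to water. The cycloaddition needs heat. After A10 all of rings A and C of the apigenin unit remain to be built from the ester, either by a Claisen-type acylation under strong base or by reduction and a chalcone route, with a silyl ether among benzyl ethers to handle.
- Comparison: five or more steps would follow the key step. The chosen strategy pays for the hindered coupling with a standard catalyst system and then delivers ring A of the apigenin unit in one operation and the pyranone in the next.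

Key step: step 12

Assumption: the C8–C3' axis of 21 is taken as freely rotating at room temperature, since the structure to be made carries no axial descriptor, so no atroposelective step is planned.

**Route**

Step 1
Reactants: 1 2,4,6-trihydroxyacetophenone
Product: 2 4,6-bis(benzyloxy)-2-hydroxyacetophenone
Conditions: BnBr (2.1 equiv), K2CO3 (2.2 equiv), DMF, rt to 60 °C
Reagents that add atoms: benzyl bromide, BrCc1ccccc1
Why: Williamson etherification; once the para hydroxyl and one ortho hydroxyl are benzylated, the last hydroxyl is locked in a hydrogen bond to the acetyl carbonyl and is much less nucleophilic, so alkylation should stop at the dibenzyl ether.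

Step 2
Reactants: 2 4,6-bis(benzyloxy)-2-hydroxyacetophenone
Product: 3 4,6-bis(benzyloxy)-2-hydroxy-3-iodoacetophenone
Conditions: NIS (1.05 equiv), TFA (10 mol %), MeCN, 0 °C to rt
Reagents that add atoms: N-iodosuccinimide, O=C1CCC(=O)N1I
Why: Electrophilic aromatic iodination; C3 is ortho to the free phenol and para to a benzyloxy group, and the phenol should direct the iodine to its own ortho position, which is the carbon that becomes C8 of the flavone.

Step 3
Reactants: 3 4,6-bis(benzyloxy)-2-hydroxy-3-iodoacetophenone; 4 4-(benzyloxy)-3-methoxybenzaldehyde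
Product: 5 (E)-1-[4,6-bis(benzyloxy)-2-hydroxy-3-iodophenyl]-3-[4-(benzyloxy)-3-methoxyphenyl]prop-2-en-1-one
Conditions: KOH (50% aq.), EtOH/THF, rt
Reagents that add atoms: none
Why: Claisen–Schmidt condensation; aldehyde 4 has no α-hydrogen, and the E alkene should result from E1cB dehydration of the aldol under thermodynamic control.

Step 4
Reactants: 5 (E)-1-[4,6-bis(benzyloxy)-2-hydroxy-3-iodophenyl]-3-[4-(benzyloxy)-3-methoxyphenyl]prop-2-en-1-one
Product: 6 5,7-bis(benzyloxy)-2-[4-(benzyloxy)-3-methoxyphenyl]-8-iodo-4H-chromen-4-one
Conditions: I2 (10 mol %), DMSO, 120 °C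
Reagents that add atoms: none
Why: Iodine-catalysed oxidative cyclisation of a 2'-hydroxychalcone (oxa-Michael closure, α-iodination, loss of HI, with DMSO as the terminal oxidant that returns HI to I2); the only free hydroxyl lies next to the iodine, so the iodine should end up at C8.

Step 5
Reactants: 7 3-bromo-4-hydroxybenzaldehyde
Product: 8 4-(benzyloxy)-3-bromobenzaldehyde
Conditions: BnBr, K2CO3, acetone, reflux
Reagents that add atoms: benzyl bromide, BrCc1ccccc1
Why: Williamson etherification of an acidic phenol (para formyl group); no competing site.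

Step 6
Reactants: 8 4-(benzyloxy)-3-bromobenzaldehyde
Product: 9 4-(benzyloxy)-3-(4,4,5,5-tetramethyl-1,3,2-dioxaborolan-2-yl)benzaldehyde
Conditions: B2pin2, Pd(dppf)Cl2 (3 mol %), KOAc, 1,4-dioxane, 90 °C
Reagents that add atoms: bis(pinacolato)diboron, CC1(C)OB(OC1(C)C)B1OC(C)(C)C(C)(C)O1
Why: Miyaura borylation; the weak acetate base allows transmetalation with the diboron reagent without promoting coupling of the product, and an aryl aldehyde is tolerated.

Step 7
Reactants: 6 5,7-bis(benzyloxy)-2-[4-(benzyloxy)-3-methoxyphenyl]-8-iodo-4H-chromen-4-one; 9 4-(benzyloxy)-3-(4,4,5,5-tetramethyl-1,3,2-dioxaborolan-2-yl)benzaldehyde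
Product: 10 4-(benzyloxy)-3-{5,7-bis(benzyloxy)-2-[4-(benzyloxy)-3-methoxyphenyl]-4-oxo-4H-chromen-8-yl}benzaldehyde
Conditions: Pd(OAc)2 (5 mol %), SPhos (10 mol %), K3PO4 (3 equiv), 9 (1.5 equiv), toluene/H2O (10:1), 100 °C
Reagents that add atoms: none
Why: Suzuki–Miyaura coupling; an aryl iodide adds readily to zerovalent palladium even between two oxygen substituents, and a bulky dialkylbiarylphosphine is the established answer to transmetalation and reductive elimination in biaryls with three ortho substituents.

Step 8
Reactants: 10 4-(benzyloxy)-3-{5,7-bis(benzyloxy)-2-[4-(benzyloxy)-3-methoxyphenyl]-4-oxo-4H-chromen-8-yl}benzaldehyde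
Product: 11 5,7-bis(benzyloxy)-2-[4-(benzyloxy)-3-methoxyphenyl]-8-[2-(benzyloxy)-5-ethynylphenyl]-4H-chromen-4-one
Conditions: dimethyl (1-diazo-2-oxopropyl)phosphonate (1.5 equiv), K2CO3 (2 equiv), MeOH/THF, 0 °C to rt
Reagents that add atoms: dimethyl (1-diazo-2-oxopropyl)phosphonate, COP(=O)(OC)C(=[N+]=[N-])C(C)=O
Why: Seyferth–Gilbert homologation in the Bestmann–Ohira form; carbonate in methanol releases the diazomethylphosphonate anion, which converts the non-enolisable aldehyde into the terminal alkyne without any base strong enough to attack the pyranone.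

Step 9
Reactants: 11 5,7-bis(benzyloxy)-2-[4-(benzyloxy)-3-methoxyphenyl]-8-[2-(benzyloxy)-5-ethynylphenyl]-4H-chromen-4-one
Product: 12 3-(4-(benzyloxy)-3-{5,7-bis(benzyloxy)-2-[4-(benzyloxy)-3-methoxyphenyl]-4-oxo-4H-chromen-8-yl}phenyl)prop-2-ynoic acid
Conditions: AgI (2 mol %), Cs2CO3 (1.5 equiv), CO2 (2 atm), DMF, 50 °C; then 1 M HCl, 0 °C
Reagents that add atoms: carbon dioxide, O=C=O
Why: Silver-catalysed C–H carboxylation of a terminal alkyne; the silver acetylide formed with carbonate base inserts CO2 to give the cesium propiolate, so no organolithium reagent meets the pyranone, and cold acidification should free the acid.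

Step 10
Reactants: 13 3,5-bis(benzyloxy)phenol
Product: 14 3,5-bis(benzyloxy)-2-bromophenol
Conditions: NBS (1.0 equiv), CH2Cl2, −78 °C
Reagents that add atoms: N-bromosuccinimide, O=C1CCC(=O)N1Br
Why: Electrophilic bromination; in a non-polar solvent at low temperature the phenol should guide the reagent to its ortho position (the two ortho positions are equivalent), while the para position is shielded between two benzyloxy groups.

Step 11
Reactants: 14 3,5-bis(benzyloxy)-2-bromophenol
Product: 17 3,5-bis(benzyloxy)-2-(trimethylsilyl)phenyl trifluoromethanesulfonate, via aryl trimethylsilyl ether 15 (not isolated), via lithium 2-silylphenolate 16 (not isolated)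
Conditions: HMDS, THF, 65 °C, then concentrate; n-BuLi, THF, −100 °C; Tf2O, −100 to −78 °C
Reagents that add atoms: hexamethyldisilazane, C[Si](C)(C)N[Si](C)(C)C; trifluoromethanesulfonic anhydride, O=S(=O)(OS(=O)(=O)C(F)(F)F)C(F)(F)F
Why: Standard one-pot entry to ortho-silylaryl triflates: O-silylation, bromine–lithium exchange, retro-Brook 1,3-shift of silicon from oxygen to carbon, and triflation of the resulting phenoxide; at −100 °C the exchange should be much faster than deprotonation of the benzylic positions.

Step 12
Reactants: 12 3-(4-(benzyloxy)-3-{5,7-bis(benzyloxy)-2-[4-(benzyloxy)-3-methoxyphenyl]-4-oxo-4H-chromen-8-yl}phenyl)prop-2-ynoic acid; 17 3,5-bis(benzyloxy)-2-(trimethylsilyl)phenyl trifluoromethanesulfonate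
Product: 19 1-[2,4-bis(benzyloxy)-6-hydroxyphenyl]-3-(4-(benzyloxy)-3-{5,7-bis(benzyloxy)-2-[4-(benzyloxy)-3-methoxyphenyl]-4-oxo-4H-chromen-8-yl}phenyl)prop-2-yn-1-one, via 3,5-bis(benzyloxy)benzyne 18 (not isolated)
Conditions: 17 (1.5 equiv), CsF (4 equiv), THF, 125 °C, sealed tube
Reagents that add atoms: none
Why: Fluoride attacks the silicon of 17 and triflate leaves, which releases aryne 18 slowly in the presence of the cesium carboxylate of 12. The carboxylate oxygen adds to the aryne carbon that carried the triflate, the one remote from the neighbouring benzyloxy group, because the electron-withdrawing C–O bond beside the triple bond distorts the aryne (wider internal angle at the remote carbon) and stabilises the aryl anion that develops next to it. This aryl anion, held ortho to the new aryl ester oxygen, attacks the acyl carbon to give a four-membered benzoxetene alkoxide that opens to the chelated cesium phenoxide of ynone 19, so the aryne has formally entered the C(=O)–O bond and O1–C8a and C4–C4a of the apigenin unit are made in one operation. The closest known reaction type is the fluoride-induced insertion of arynes into the C–O bond of carboxylic acids to give ortho-hydroxyaryl ketones, which covers arylpropiolic acids and is in mechanism an anionic Fries-type acyl shift. No ring is closed in the isolated product (the four-membered ring is only a transient) and no stereocentre is formed. The step needs regioselectivity across the unsymmetrical aryne, secured by the flanking benzyloxy group as described, and chemoselectivity for acyl transfer over protonation of the aryl anion to the simple aryl ester, which aprotic THF, the high temperature and the excess of CsF should favour. The chrysoeriol pyranone, the alkyne and the benzyl ethers offer the aryne no acidic or strongly nucleophilic site, and any 20 formed in the pot by closure of the phenoxide is the product of step 13, so the crude mixture can be carried forward.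

Step 13
Reactants: 19 1-[2,4-bis(benzyloxy)-6-hydroxyphenyl]-3-(4-(benzyloxy)-3-{5,7-bis(benzyloxy)-2-[4-(benzyloxy)-3-methoxyphenyl]-4-oxo-4H-chromen-8-yl}phenyl)prop-2-yn-1-one
Product: 20 5,7-bis(benzyloxy)-8-{2-(benzyloxy)-5-[5,7-bis(benzyloxy)-4-oxo-4H-chromen-2-yl]phenyl}-2-[4-(benzyloxy)-3-methoxyphenyl]-4H-chromen-4-one
Conditions: DMAP (20 mol %), DMF, 30 °C
Reagents that add atoms: none
Why: Amine-catalysed 6-endo-dig oxa-Michael cyclisation of an ortho-hydroxyaryl ynone; DMAP adds to the alkyne β-carbon to give a β-pyridinium enolate, the phenol oxygen then attacks the same carbon and DMAP is expelled, which should enforce six-membered closure over 5-exo formation of the aurone.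

Step 14
Reactants: 20 5,7-bis(benzyloxy)-8-{2-(benzyloxy)-5-[5,7-bis(benzyloxy)-4-oxo-4H-chromen-2-yl]phenyl}-2-[4-(benzyloxy)-3-methoxyphenyl]-4H-chromen-4-one
Product: 21 8-[5-(5,7-dihydroxy-4-oxo-4H-chromen-2-yl)-2-hydroxyphenyl]-5,7-dihydroxy-2-(4-hydroxy-3-methoxyphenyl)-4H-chromen-4-one (target)
Conditions: H2 (1 atm), 10% Pd/C, THF/MeOH (1:1), rt
Reagents that add atoms: none
Why: Catalytic hydrogenolysis of six aryl benzyl ethers; the aryl methyl ether is inert, and at atmospheric pressure with monitoring of hydrogen uptake the conjugated C2=C3 bonds of the two pyranones should be spared.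

**Compound list**

1 | 2,4,6-trihydroxyacetophenone | CC(=O)c1c(O)cc(O)cc1O | starting material
2 | 4,6-bis(benzyloxy)-2-hydroxyacetophenone | CC(=O)c1c(O)cc(OCc2ccccc2)cc1OCc1ccccc1 | intermediate
3 | 4,6-bis(benzyloxy)-2-hydroxy-3-iodoacetophenone | CC(=O)c1c(O)c(I)c(OCc2ccccc2)cc1OCc1ccccc1 | intermediate
4 | 4-(benzyloxy)-3-methoxybenzaldehyde (O-benzylvanillin) | COc1cc(C=O)ccc1OCc1ccccc1 | starting material
5 | (E)-1-[4,6-bis(benzyloxy)-2-hydroxy-3-iodophenyl]-3-[4-(benzyloxy)-3-methoxyphenyl]prop-2-en-1-one | COc1cc(/C=C/C(=O)c2c(O)c(I)c(OCc3ccccc3)cc2OCc2ccccc2)ccc1OCc1ccccc1 | intermediate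
6 | 5,7-bis(benzyloxy)-2-[4-(benzyloxy)-3-methoxyphenyl]-8-iodo-4H-chromen-4-one | COc1cc(-c2cc(=O)c3c(OCc4ccccc4)cc(OCc4ccccc4)c(I)c3o2)ccc1OCc1ccccc1 | intermediate
7 | 3-bromo-4-hydroxybenzaldehyde | O=Cc1ccc(O)c(Br)c1 | starting material
8 | 4-(benzyloxy)-3-bromobenzaldehyde | O=Cc1ccc(OCc2ccccc2)c(Br)c1 | intermediate
9 | 4-(benzyloxy)-3-(4,4,5,5-tetramethyl-1,3,2-dioxaborolan-2-yl)benzaldehyde | O=Cc1ccc(OCc2ccccc2)c(B2OC(C)(C)C(C)(C)O2)c1 | intermediate
10 | 4-(benzyloxy)-3-{5,7-bis(benzyloxy)-2-[4-(benzyloxy)-3-methoxyphenyl]-4-oxo-4H-chromen-8-yl}benzaldehyde | COc1cc(-c2cc(=O)c3c(OCc4ccccc4)cc(OCc4ccccc4)c(-c4cc(C=O)ccc4OCc4ccccc4)c3o2)ccc1OCc1ccccc1 | intermediate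
11 | 5,7-bis(benzyloxy)-2-[4-(benzyloxy)-3-methoxyphenyl]-8-[2-(benzyloxy)-5-ethynylphenyl]-4H-chromen-4-one | COc1cc(-c2cc(=O)c3c(OCc4ccccc4)cc(OCc4ccccc4)c(-c4cc(C#C)ccc4OCc4ccccc4)c3o2)ccc1OCc1ccccc1 | intermediate
12 | 3-(4-(benzyloxy)-3-{5,7-bis(benzyloxy)-2-[4-(benzyloxy)-3-methoxyphenyl]-4-oxo-4H-chromen-8-yl}phenyl)prop-2-ynoic acid | COc1cc(-c2cc(=O)c3c(OCc4ccccc4)cc(OCc4ccccc4)c(-c4cc(C#CC(=O)O)ccc4OCc4ccccc4)c3o2)ccc1OCc1ccccc1 | intermediate
13 | 3,5-bis(benzyloxy)phenol | Oc1cc(OCc2ccccc2)cc(OCc2ccccc2)c1 | starting material
14 | 3,5-bis(benzyloxy)-2-bromophenol | Oc1cc(OCc2ccccc2)cc(OCc2ccccc2)c1Br | intermediate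
15 | [3,5-bis(benzyloxy)-2-bromophenoxy]trimethylsilane | C[Si](C)(C)Oc1cc(OCc2ccccc2)cc(OCc2ccccc2)c1Br | intermediate
16 | lithium 3,5-bis(benzyloxy)-2-(trimethylsilyl)phenolate | [Li+].[O-]c1cc(OCc2ccccc2)cc(OCc2ccccc2)c1[Si](C)(C)C | intermediate
17 | 3,5-bis(benzyloxy)-2-(trimethylsilyl)phenyl trifluoromethanesulfonate | C[Si](C)(C)c1c(OS(=O)(=O)C(F)(F)F)cc(OCc2ccccc2)cc1OCc1ccccc1 | intermediate
18 | 3,5-bis(benzyloxy)benzyne (3,5-bis(benzyloxy)-1,2-didehydrobenzene) | C1#CC(OCc2ccccc2)=CC(OCc2ccccc2)=C1 | intermediate
19 | 1-[2,4-bis(benzyloxy)-6-hydroxyphenyl]-3-(4-(benzyloxy)-3-{5,7-bis(benzyloxy)-2-[4-(benzyloxy)-3-methoxyphenyl]-4-oxo-4H-chromen-8-yl}phenyl)prop-2-yn-1-one | COc1cc(-c2cc(=O)c3c(OCc4ccccc4)cc(OCc4ccccc4)c(-c4cc(C#CC(=O)c5c(O)cc(OCc6ccccc6)cc5OCc5ccccc5)ccc4OCc4ccccc4)c3o2)ccc1OCc1ccccc1 | intermediate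
20 | 5,7-bis(benzyloxy)-8-{2-(benzyloxy)-5-[5,7-bis(benzyloxy)-4-oxo-4H-chromen-2-yl]phenyl}-2-[4-(benzyloxy)-3-methoxyphenyl]-4H-chromen-4-one | COc1cc(-c2cc(=O)c3c(OCc4ccccc4)cc(OCc4ccccc4)c(-c4cc(-c5cc(=O)c6c(OCc7ccccc7)cc(OCc7ccccc7)cc6o5)ccc4OCc4ccccc4)c3o2)ccc1OCc1ccccc1 | intermediate
21 | 8-[5-(5,7-dihydroxy-4-oxo-4H-chromen-2-yl)-2-hydroxyphenyl]-5,7-dihydroxy-2-(4-hydroxy-3-methoxyphenyl)-4H-chromen-4-one (CNP0179340.0) | COc1cc(-c2cc(=O)c3c(O)cc(O)c(-c4cc(-c5cc(=O)c6c(O)cc(O)cc6o5)ccc4O)c3o2)ccc1O | target

**Step count and risks**

Total step count: 14. Longest linear sequence: 10 steps (steps 1, 2, 3, 4, 7, 8, 9, 12, 13, 14) from 1. Steps 5 and 6 and steps 10 and 11 are side branches.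

Least certain steps:

Step 12 (key step). The most likely failure is protonation of the aryl anion by a second molecule of acid before the acyl shift, which would stop the sequence at simple O-arylation. Further arylation of the product phenoxide by excess aryne and 5-exo closure of the phenoxide onto the alkyne in the hot basic medium could also erode the outcome. The fallback sets out from alkyne 11 and phenol 13 and comes back at 20. Phenol 13 would be iodinated ortho to the hydroxyl (NIS, CH2Cl2, −78 °C) to 3,5-bis(benzyloxy)-2-iodophenol F1. F1 and 11 would then be joined by palladium-catalysed carbonylative Sonogashira annulation (PdCl2(PPh3)2, CO 1 atm, Et2NH, DMF, 90 °C). The acylpalladium species from F1 and CO is captured by the alkyne, and the diethylamine steers ynone 19, formed in the flask, to six-membered closure, which gives 20 directly.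

Step 7. Transmetalation and reductive elimination at the doubly ortho-substituted C8 may be slow enough for protodeboronation of 9 and reductive loss of iodine from 6 to win. The fallback sets out from bromide 8 and comes back at 10. Bromide 8 would be stannylated (Me3SnSnMe3, Pd(PPh3)4, toluene, 100 °C) to 4-(benzyloxy)-3-(trimethylstannyl)benzaldehyde F2, and F2 coupled with 6 under copper-assisted Stille conditions (Pd(PPh3)4, CuI, CsF, DMF, 60 °C). Fluoride and copper speed the transfer of hindered aryl groups from tin, and the partner cannot protodeboronate.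

Step 9. The carboxylation is reversible, so loss of CO2 from the propiolate when the pressure is released warm, or incomplete conversion, would leave 11 mixed with 12. The fallback sets out from 11 and comes back at 12. Alkyne 11 would be deprotonated with the non-nucleophilic base LiHMDS (THF, −78 °C) and acylated with methyl chloroformate to the methyl prop-2-ynoate F3. F3 would be saponified with LiOH (THF/H2O, 0 °C) and acidified with cold 1 M HCl, conditions too mild to open the pyranone.

Step 13. Five-membered closure to the aurone may compete, because the aroyl group with two ortho substituents is twisted and the 6-endo path is slowed. The fallback sets out from 19 and comes back at 20. Diethylamine (excess, EtOH/THF, rt) would add to the ynone to give the (E)-β-(diethylamino)enone F4, which removes the alkyne before any ring closure. Heating F4 in EtOH would then let the phenol attack the enaminone carbon and expel diethylamine, a closure that can only be six-membered.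

Step 4. HI formed at 120 °C could remove or shift the iodine on the electron-rich ring A, or cleave the C5 benzyl ether. The fallback sets out from chalcone 5 and comes back at 6. Chalcone 5 would be isomerised with NaOAc in refluxing EtOH to the racemic 8-iodoflavanone F5, and F5 dehydrogenated with DDQ in refluxing 1,4-dioxane, so that no hydrogen iodide is formed at any point.

**Further compounds**

F1 | step 12 | 3,5-bis(benzyloxy)-2-iodophenol | Oc1cc(OCc2ccccc2)cc(OCc2ccccc2)c1I
F2 | step 7 | 4-(benzyloxy)-3-(trimethylstannyl)benzaldehyde | O=Cc1ccc(OCc2ccccc2)c([Sn](C)(C)C)c1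
F3 | step 9 | methyl 3-(4-(benzyloxy)-3-{5,7-bis(benzyloxy)-2-[4-(benzyloxy)-3-methoxyphenyl]-4-oxo-4H-chromen-8-yl}phenyl)prop-2-ynoate | COc1cc(-c2cc(=O)c3c(OCc4ccccc4)cc(OCc4ccccc4)c(-c4cc(C#CC(=O)OC)ccc4OCc4ccccc4)c3o2)ccc1OCc1ccccc1
F4 | step 13 | (E)-1-[2,4-bis(benzyloxy)-6-hydroxyphenyl]-3-(4-(benzyloxy)-3-{5,7-bis(benzyloxy)-2-[4-(benzyloxy)-3-methoxyphenyl]-4-oxo-4H-chromen-8-yl}phenyl)-3-(diethylamino)prop-2-en-1-one | COc1cc(-c2cc(=O)c3c(OCc4ccccc4)cc(OCc4ccccc4)c(-c4cc(/C(=C\C(=O)c5c(O)cc(OCc6ccccc6)cc5OCc5ccccc5)N(CC)CC)ccc4OCc4ccccc4)c3o2)ccc1OCc1ccccc1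
F5 | step 4 | racemic 5,7-bis(benzyloxy)-2-[4-(benzyloxy)-3-methoxyphenyl]-8-iodochroman-4-one | COc1cc(C2CC(=O)c3c(OCc4ccccc4)cc(OCc4ccccc4)c(I)c3O2)ccc1OCc1ccccc1
A1 | alternative 1 | 3-ethoxycyclobut-2-en-1-one | CCOC1=CC(=O)C1
A2 | alternative 1 | triisopropyl({[2-(benzyloxy)-5-(1,3-dioxolan-2-yl)phenyl]ethynyl}oxy)silane | CC(C)[Si](OC#Cc1cc(C2OCCO2)ccc1OCc1ccccc1)(C(C)C)C(C)C
A3 | alternative 1 | 2-[2-(benzyloxy)-5-(1,3-dioxolan-2-yl)phenyl]-5-ethoxy-3-(triisopropylsiloxy)phenol | CCOc1cc(O)c(-c2cc(C3OCCO3)ccc2OCc2ccccc2)c(O[Si](C(C)C)(C(C)C)C(C)C)c1
A4 | alternative 2 | (E)-4,6-bis(benzyloxy)-3-{2-(benzyloxy)-5-[5,7-bis(benzyloxy)-4-oxo-4H-chromen-2-yl]phenyl}-2-(methoxymethoxy)benzaldehyde oxime | COCOc1c(/C=N/O)c(OCc2ccccc2)cc(OCc2ccccc2)c1-c1cc(-c2cc(=O)c3c(OCc4ccccc4)cc(OCc4ccccc4)cc3o2)ccc1OCc1ccccc1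
A5 | alternative 2 | 4,6-bis(benzyloxy)-3-{2-(benzyloxy)-5-[5,7-bis(benzyloxy)-4-oxo-4H-chromen-2-yl]phenyl}-2-(methoxymethoxy)benzonitrile oxide | COCOc1c(C#[N+][O-])c(OCc2ccccc2)cc(OCc2ccccc2)c1-c1cc(-c2cc(=O)c3c(OCc4ccccc4)cc(OCc4ccccc4)cc3o2)ccc1OCc1ccccc1
A6 | alternative 2 | 1-(benzyloxy)-4-ethynyl-2-methoxybenzene | C#Cc1ccc(OCc2ccccc2)c(OC)c1
A7 | alternative 2 | 3-(biaryl)-5-[4-(benzyloxy)-3-methoxyphenyl]isoxazole carrying the protected apigenin unit | COCOc1c(-c2cc(-c3ccc(OCc4ccccc4)c(OC)c3)on2)c(OCc2ccccc2)cc(OCc2ccccc2)c1-c1cc(-c2cc(=O)c3c(OCc4ccccc4)cc(OCc4ccccc4)cc3o2)ccc1OCc1ccccc1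
A8 | alternative 3 | methyl coumalate (methyl 2-oxo-2H-pyran-5-carboxylate) | COC(=O)C1=COC(=O)C=C1
A9 | alternative 3 | 5,7-bis(benzyloxy)-2-[4-(benzyloxy)-3-methoxyphenyl]-8-[(triisopropylsiloxy)ethynyl]-4H-chromen-4-one | COc1cc(-c2cc(=O)c3c(OCc4ccccc4)cc(OCc4ccccc4)c(C#CO[Si](C(C)C)(C(C)C)C(C)C)c3o2)ccc1OCc1ccccc1
A10 | alternative 3 | methyl 3-{5,7-bis(benzyloxy)-2-[4-(benzyloxy)-3-methoxyphenyl]-4-oxo-4H-chromen-8-yl}-4-(triisopropylsiloxy)benzoate | COc1cc(-c2cc(=O)c3c(OCc4ccccc4)cc(OCc4ccccc4)c(-c4cc(C(=O)OC)ccc4O[Si](C(C)C)(C(C)C)C(C)C)c3o2)ccc1OCc1ccccc1
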